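Elm, the flask asked about, reads 16% Z at 5.00 min and 26% at 90.0 min, so we count how many turnovers lie in that time.

| flask | G | J | temperature | remark | time |
|---|---|---|---|---|---|
| elm | 0.10 M | 0.20 M | 25 °C | the very flask that is asked about, followed so far |  |
| oak | 0.15 M | 0.20 M | 20 °C | run made earlier |  |
| flask | 0.10 M | 0.200 M | 25 °C |  | 1.5 h |

- elm (time / min: Z / %): 5.00: 16; 15.0: 19; 25.0: 23; 40.0: 21; 50.0: 21; 80.0: 25; 90.0: 26
- oak (time / s: Z / %): 15.0: 0; 30.0: 1; 50.0: 0; 60.0: 1; 80.0: 4; 90.0: 2; 120: 4

(each reading ± 2 percentage points)

- green: change nothing and wait 3.0 h more
- red: at 1.5 h take out 90% of the Z then present, then wait 3.0 h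
- amber: at 1.5 h add J, 100% of the amount charged, then wait 3.0 h
- ochre: at 1.5 h raise the temperature by 25 K, then wait 3.0 h

1. Z, in percent of the G first charged, at 1.5 h
2. what to do for the largest gain in Z; "none" if nothing gains more than 2 percentage points (green / red / amber / ochre / none)
3. Z present, with what was taken out counted in, in percent of the G first charged, after red
4. Z present, with what was taken out counted in, in percent of the G first charged, after ochre

- Z taken out counts as made
- additions bring no volume worth counting

We work by hand, in fractions of the G charged. First comes the level. The 6 elm readings from 15.0 min on average 22.5%. The last one stands 3.5 percentage points above that, against a scatter of 2 points, so we take them as flat.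

Next comes the pace. At 5.00 min the gap to the level is 6.5 points, so it has shrunk by a factor of 3.46. The turnover, the time in which that gap halves, is therefore 2.79 min.

So 1.5 h holds 32.2 turnovers. Each one halves the gap, so elm stands at its level. We commit to 22.5% at 1.5 h, and we expect no gain from green.

The weak link is the single reading at 5.00 min. If we widen its gap by the scatter, the turnover becomes 3.56 min. That still leaves 25.3 turnovers in 1.5 h, and 50.6 more in the further 3.0 h. We therefore expect each option to end at a new level of its own. Elm cannot show where those levels lie, so we give no number for red or ochre.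

The forecast gives 25% now, ochre as the best move, 47% after red and 80% after ochre, and it reads elm as “a fast phase that shuts off, then a slow one”.

The flask gives 23.0% at 1.5 h. Green adds 0 points, red 15 points, amber 4.3 points and ochre 24 points, so ochre is the best move. Red ends at 38.5% and ochre at 47.2%.

    G + J → E (k = 2.01 /M/s, Ea = 39.0 kJ/mol)
    J + E ⇌ Z (K = 76.1 /M, k = 0.0657 /M/s, Ea = 50.0 kJ/mol, ΔH = −34.0 kJ/mol)
    Z ⇌ D (K = 2.60, k = 0.156 /s, Ea = 67.0 kJ/mol, ΔH = −79.0 kJ/mol)
    (constants at 25 °C)

Z stands at 23.0% mainly because it passes on to D and back: with that path taken away, the same flask gives 69.7%. Our turnover of 2.79 min, read from the rise of Z, stands beside the 1.94 min by which the path from Z to D had done half its turnover up to 1.5 h. That step, both ways together, has a relaxation half-life of 0.0535 min, shorter than 1.5 h, and at 1.5 h the flask holds 2.60 D per Z, the equilibrium ratio. The neighbour flask, charged with 0.34 M of J, has had the same time and holds 2.60 D per Z, with Z at 27.1%.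

The readings were generated by integration for an exercise; scatter was added.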